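7.43 d is the number I start from: the half-life of the target late in the north-west run, as read between 8.00 d and 15.0 d.

| setting | north-west | teal | violet | grey | green | amber |
|---|---|---|---|---|---|---|
| substrate | 0.036 M | 0.050 M | 0.080 M | 0.12 M | 0.15 M | 0.25 M |
| free catalyst | 1.3 mol% | 1.3 mol% | 1.3 mol% | 1.3 mol% | 1.3 mol% | 1.3 mol% |
| remark | run made earlier |  |  |  |  |  |
| time |  | 20 d | 20 d | 20 d | 20 d | 20 d |

north-west run (percent of the substrate charged)

| time / d | target / % |
|---|---|
| 1.04 | 47.7 |
| 2.00 | 65.3 |
| 4.00 | 62.0 |
| 8.00 | 36.9 |
| 15.0 | 19.2 |

(standard deviation of a reading: 1 percentage point)

- the earlier runs were read with a standard deviation of 1 percentage point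
- "hardly changes" means that all values lie within two and a half points (for a concentration: within two and a half percent of the largest)
- no earlier run changes the charge of free catalyst; that part of a forecast is a guess

1. [target] at the end for teal, violet, grey, green, amber, in this order
2. how the row runs (falls, then rises / rises, then falls / falls all the way / rises all the way / hardly changes)

The north-west flask is teal's close neighbour, with the same 1.3 mol% of free catalyst but 0.036 M of substrate against 0.050 M. Its first reading gives a filling time, the time the north-west run would need to make its charge into target at the opening speed: 2.18 d. Its highest reading stands at 2.00 d, but that is just the best sampled point: the readings place the handover from making to loss somewhere between 1.04 d and 4.00 d. Because the filling time is shorter than the half-life and both are shorter than 20 d, I expect teal's end to belong to the loss.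

Which loss? The north-west run can't prove it. Its apparent constant falls from 0.130 /d to 0.0933 /d, as a second-order loss would show, but so would a loss running back towards a floor.

I commit to a first-order loss, which takes a fixed share per day at any charge. Teal then follows the north-west curve in percent, while its c(target) stands 1.39 times higher. Running the last reading on for 5.00 d gives the end share, the percent of the charge standing as target at 20 d: 12.0 %. It leans low, since I hold a falling constant flat. Multiplied by the charge, it gives 0.00600 M for teal and 0.0301 M for amber.

The forecast gives 0.0054 M, 0.0055 M, 0.0056 M, 0.0057 M and 0.0057 M, so its shape is rises all the way, on the ground that "Second-order loss forgets its starting concentration". We part at amber, where I hold more than the forecast.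

The flask gives 0.00704 M, 0.0112 M, 0.0167 M, 0.0208 M and 0.0345 M, and the shape is rises all the way.

    substrate + free catalyst ⇌ catalyst intermediate (K = 29.0 /M, k = 470 /M/h)
    target ⇌ isomer of the product (K = 7.60, k = 0.00700 /h)
    catalyst intermediate → free catalyst + target (k = 4.20 /h)

Teal ends at 14.1 % of its charge against my end share of 12.0 %. Amber ends at 13.8 % of its charge, where the end share gave 0.0301 M against its 0.0345 M. In teal the target and the isomer of the product relax into each other with a half-life of 3.65 d, both ways together, which is shorter than the 20 d of the run. Teal holds 14.1 % target and 85.9 % isomer of the product at 20.0 d, and 11.6 % target at 200 d.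

The runs stem from a simulated flask from invented constants.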